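**Retrosynthetic overview**
- The last bond is C8–O: the 2,5-dihydrofuran of the target is traced back to the (5R,6S)-5,6-epoxide of (6'R)-β,ε-carotene, by a vinyl-oxirane to dihydrofuran ring expansion under a chiral Brønsted acid that fixes C8.
- The C40 epoxide is cut at C11=C12 (Wittig) into an epoxy C15 phosphonium salt and a C25 ε-aldehyde.
- The C25 aldehyde is cut at C11'=C12' (Wittig) into the ε C15 phosphonium salt, made from (R)-α-ionone and a vinyl Grignard reagent, and the symmetric C10 dialdehyde.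
- The epoxy C15 salt comes from epoxy-β-ionone, which comes from Sharpless epoxidation (C–O) of β-cyclogeraniol; this fixes C5 and C6.
- Ring order: both six-membered rings are bought intact; the oxirane is made first, the dihydrofuran last by its ring expansion.

Assumption: (R)-α-ionone of high ee (natural flavour grade) and β-cyclogeraniol are taken as catalogue items; positions are given in carotenoid numbering (primed locants for the ε half); polyene steps run under argon in dim light.

Step 1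
Reactants: 1 (R)-α-ionone; 2 vinylmagnesium bromide
Product: 3 (1E,3RS)-3-methyl-1-[(1R)-2,6,6-trimethylcyclohex-2-en-1-yl]penta-1,4-dien-3-ol (vinyl-α-ionol)
Conditions: THF, −20 → 0 °C; then H2O
Reagents that add atoms: vinylmagnesium bromide (2), C=C[Mg]Br
Why: Grignard 1,2-addition to the enone carbonyl outruns conjugate addition at the hindered C7'; the purchased C6' centre is untouched and the new carbinol centre (both epimers) is erased in step 2.

Step 2
Reactants: 3 vinyl-α-ionol
Product: 4 [(2E,4E)-3-methyl-5-[(1R)-2,6,6-trimethylcyclohex-2-en-1-yl]penta-2,4-dien-1-yl]triphenylphosphonium bromide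
Conditions: PPh3·HBr (1.05 equiv), MeOH, rt, 24 h; crystallise the E salt
Reagents that add atoms: triphenylphosphine hydrobromide, [Br-].[PH+](c1ccccc1)(c1ccccc1)c1ccccc1
Why: SN1' allylic substitution: the weak acid ionises the tertiary bis-allylic alcohol to a pentadienyl cation that PPh3 captures at the unhindered terminus, the standard C15 Wittig-salt preparation, which leaves C6' alone.

Step 3
Reactants: 4 ε C15 phosphonium bromide; 5 (2E,4E,6E)-2,7-dimethylocta-2,4,6-trienedial
Product: 6 (2E,4E,6E,8E,10E,12E)-2,7,11-trimethyl-13-[(1R)-2,6,6-trimethylcyclohex-2-en-1-yl]trideca-2,4,6,8,10,12-hexaenal (C25 aldehyde)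
Conditions: NaOMe (1.1 equiv), 5 (3 equiv), CH2Cl2/MeOH, −10 °C → rt; then I2 (cat.), hexane, rt, light
Reagents that add atoms: none
Why: Wittig olefination forms C11'=C12'; the excess of the symmetric dial makes mono-olefination dominant, and the E/Z mixture at the new bond is equilibrated to all-E by iodine catalysis.

Step 4
Reactants: 7 β-cyclogeraniol
Product: 8 [(1R,6R)-2,2,6-trimethyl-7-oxabicyclo[4.1.0]heptan-1-yl]methanol
Conditions: Ti(OiPr)4 (10 mol %), D-(−)-diethyl tartrate (12 mol %), t-BuOOH (2 equiv), 4 Å MS, CH2Cl2, −20 °C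
Reagents that add atoms: tert-butyl hydroperoxide, CC(C)(C)OO
Why: Sharpless asymmetric epoxidation: the titanium tartrate complex binds the allylic hydroxyl and delivers oxygen to one face of the tetrasubstituted alkene; the D-(−)-tartrate gives the (1R,6R) epoxy alcohol, which is the future 5R,6S oxirane.

Step 5
Reactants: 8 epoxy alcohol; 9 1-(triphenyl-λ5-phosphanylidene)propan-2-one
Product: 11 (3E)-4-[(1S,6R)-2,2,6-trimethyl-7-oxabicyclo[4.1.0]heptan-1-yl]but-3-en-2-one ((5R,6S)-5,6-epoxy-β-ionone), via epoxy aldehyde 10 (not isolated)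
Conditions: Dess–Martin periodinane (1.3 equiv), 9 (1.5 equiv), CH2Cl2, 0 → 40 °C
Reagents that add atoms: 1-(triphenyl-λ5-phosphanylidene)propan-2-one (9), CC(=O)C=P(c1ccccc1)(c1ccccc1)c1ccccc1
Why: Dess–Martin oxidation run in the presence of the stabilised ylide traps the non-enolisable epoxy aldehyde at once in an E-selective Wittig reaction; neither stereocentre can epimerise.

Step 6
Reactants: 11 (5R,6S)-5,6-epoxy-β-ionone; 2 vinylmagnesium bromide
Product: 12 (1E,3RS)-3-methyl-1-[(1S,6R)-2,2,6-trimethyl-7-oxabicyclo[4.1.0]heptan-1-yl]penta-1,4-dien-3-ol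
Conditions: THF, −78 → −20 °C; then H2O
Reagents that add atoms: vinylmagnesium bromide (2), C=C[Mg]Br
Why: Grignard 1,2-addition to the methyl ketone at low temperature leaves the hindered tetrasubstituted oxirane intact; the carbinol epimers are irrelevant.

Step 7
Reactants: 12 epoxy vinyl carbinol
Product: 13 [(2E,4E)-3-methyl-5-[(1S,6R)-2,2,6-trimethyl-7-oxabicyclo[4.1.0]heptan-1-yl]penta-2,4-dien-1-yl]triphenylphosphonium bromide
Conditions: PPh3·HBr (1.0 equiv), CH2Cl2/MeOH, 0 °C; crystallise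
Reagents that add atoms: triphenylphosphine hydrobromide, [Br-].[PH+](c1ccccc1)(c1ccccc1)c1ccccc1
Why: The same SN1' Wittig-salt formation as step 2; the carbinol ionises far more readily than the oxirane, whose C6 cation would be stabilised only by a short diene carrying the electron-poor phosphonium end, so the epoxide should survive the cold, stoichiometric acid.

Step 8
Reactants: 13 epoxy C15 phosphonium bromide; 6 C25 aldehyde
Product: 14 (5R,6S,6'R)-5,6-epoxy-5,6-dihydro-β,ε-carotene (all-E)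
Conditions: NaOMe (1.1 equiv), CH2Cl2/MeOH, 0 °C → rt; then n-heptane, 80 °C (Z → E); base-washed silica
Reagents that add atoms: none
Why: Wittig olefination under basic conditions, to which the oxirane is stable, forms C11=C12 and completes the C40 skeleton; the new double bond is equilibrated thermally, without acid or iodine.

Step 9
Reactants: 14 (5R,6S,6'R)-5,6-epoxy-5,6-dihydro-β,ε-carotene
Product: 15 (5R,8R,6'R)-5,8-epoxy-5,8-dihydro-β,ε-carotene (target)
Conditions: (R)-3,3'-bis(2,4,6-triisopropylphenyl)-1,1'-binaphthyl-2,2'-diyl hydrogen phosphate (5 mol %), toluene, 4 Å MS, −40 °C, dark, 1–2 h; then Et3N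
Reagents that add atoms: none
Why: Proposed new method: a catalyst-controlled epoxide-to-furanoid ring expansion in which the phosphoric acid protonates the oxirane, the C6–O bond ionises with help of the polyene to a polyenyl cation held as a contact ion pair with the chiral phosphate in toluene, and the C5 hydroxyl (hydrogen-bonded to the phosphoryl oxygen; C5–O is never broken, so 5R is kept) closes onto C8 to form the C8–O bond and the dihydrofuran ring; since rotation about C7–C8 in the cation is fast, the face of C8 that is attacked is decided only in the ring-closing transition state inside the chiral pocket (Curtin–Hammett), and low temperature, a weak acid and the amine quench keep the labile allylic ether from re-ionising and epimerising; the closest known chemistry is the achiral acid-catalysed 5,6-epoxide to 5,8-furanoid rearrangement of carotenoids (about 1:1 at C8) together with chiral phosphoric acid ion-pair catalysis of C–O bond formation at allylic and oxocarbenium cations; the (R)-acid is taken as the antipode matched to 8R, and the (S)-acid is the first variable if it is not.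

**Compound list**
1 | (R)-α-ionone, (3E)-4-[(1R)-2,6,6-trimethylcyclohex-2-en-1-yl]but-3-en-2-one | CC1=CCCC(C)(C)[C@H]1/C=C/C(C)=O | starting material
2 | vinylmagnesium bromide | C=C[Mg]Br | starting material
3 | (1E,3RS)-3-methyl-1-[(1R)-2,6,6-trimethylcyclohex-2-en-1-yl]penta-1,4-dien-3-ol | CC1=CCCC(C)(C)[C@H]1/C=C/C(C)(O)C=C | intermediate
4 | [(2E,4E)-3-methyl-5-[(1R)-2,6,6-trimethylcyclohex-2-en-1-yl]penta-2,4-dien-1-yl]triphenylphosphonium bromide | CC1=CCCC(C)(C)[C@H]1/C=C/C(C)=C/C[P+](c1ccccc1)(c1ccccc1)c1ccccc1.[Br-] | intermediate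
5 | (2E,4E,6E)-2,7-dimethylocta-2,4,6-trienedial | O=C/C(C)=C/C=C/C=C(C)/C=O | starting material
6 | (2E,4E,6E,8E,10E,12E)-2,7,11-trimethyl-13-[(1R)-2,6,6-trimethylcyclohex-2-en-1-yl]trideca-2,4,6,8,10,12-hexaenal | CC1=CCCC(C)(C)[C@H]1/C=C/C(C)=C/C=C/C(C)=C/C=C/C=C(C)/C=O | intermediate
7 | β-cyclogeraniol, (2,6,6-trimethylcyclohex-1-en-1-yl)methanol | CC1=C(CO)C(C)(C)CCC1 | starting material
8 | [(1R,6R)-2,2,6-trimethyl-7-oxabicyclo[4.1.0]heptan-1-yl]methanol | C[C@@]12CCCC(C)(C)[C@]1(CO)O2 | intermediate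
9 | 1-(triphenyl-λ5-phosphanylidene)propan-2-one | CC(=O)C=P(c1ccccc1)(c1ccccc1)c1ccccc1 | starting material
10 | (1S,6R)-2,2,6-trimethyl-7-oxabicyclo[4.1.0]heptane-1-carbaldehyde | C[C@@]12CCCC(C)(C)[C@]1(C=O)O2 | intermediate (not isolated)
11 | (3E)-4-[(1S,6R)-2,2,6-trimethyl-7-oxabicyclo[4.1.0]heptan-1-yl]but-3-en-2-one | C[C@@]12CCCC(C)(C)[C@]1(/C=C/C(C)=O)O2 | intermediate
12 | (1E,3RS)-3-methyl-1-[(1S,6R)-2,2,6-trimethyl-7-oxabicyclo[4.1.0]heptan-1-yl]penta-1,4-dien-3-ol | C[C@@]12CCCC(C)(C)[C@]1(/C=C/C(C)(O)C=C)O2 | intermediate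
13 | [(2E,4E)-3-methyl-5-[(1S,6R)-2,2,6-trimethyl-7-oxabicyclo[4.1.0]heptan-1-yl]penta-2,4-dien-1-yl]triphenylphosphonium bromide | C[C@@]12CCCC(C)(C)[C@]1(/C=C/C(C)=C/C[P+](c3ccccc3)(c3ccccc3)c3ccccc3)O2.[Br-] | intermediate
14 | (5R,6S,6'R)-5,6-epoxy-5,6-dihydro-β,ε-carotene | CC1=CCCC(C)(C)[C@H]1/C=C/C(C)=C/C=C/C(C)=C/C=C/C=C(C)/C=C/C=C(C)/C=C/[C@@]12O[C@]1(C)CCCC2(C)C | intermediate
15 | (5R,8R,6'R)-5,8-epoxy-5,8-dihydro-β,ε-carotene | CC1=CCCC(C)(C)[C@H]1/C=C/C(C)=C/C=C/C(C)=C/C=C/C=C(C)/C=C/C=C(\C)[C@H]1C=C2C(C)(C)CCC[C@@]2(C)O1 | target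

**Step count**
Total steps: 9. Longest linear sequence: 6 steps (steps 4 to 9, from 7).

**Three steps most likely to fail**

Step 9 (the proposed new step). The chiral acid may give no useful 8R:8S bias, or the product may epimerise. The fallback is known chemistry and sets out from 14. A trace of HCl in CHCl3 (or 0.1% CF3CO2H in CH2Cl2) at 0 °C brings about the classical epoxide–furanoid rearrangement and gives a roughly 1:1 mixture of 15 and its C8 epimer, (5R,8S,6'R)-5,8-epoxy-5,8-dihydro-β,ε-carotene F1. The two are separated by preparative HPLC, as is usual for furanoid oxides; F1 can be re-equilibrated with acid and recycled. The sequence comes back to the route at 15.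

Step 7. The acid needed for salt formation may open or rearrange the oxirane. The fallback reverses the polarity of the last Wittig reaction so that the epoxide never meets acid; it sets out from 11 (and uses 6) and comes back at 14. Horner–Wadsworth–Emmons reaction of 11 with diethyl (cyanomethyl)phosphonate and NaH gives (2E,4E)-3-methyl-5-[(1S,6R)-2,2,6-trimethyl-7-oxabicyclo[4.1.0]heptan-1-yl]penta-2,4-dienenitrile F2, from which the 2Z isomer is removed. i-Bu2AlH at −78 °C and hydrolysis on wet silica give (2E,4E)-3-methyl-5-[(1S,6R)-2,2,6-trimethyl-7-oxabicyclo[4.1.0]heptan-1-yl]penta-2,4-dienal F3. In parallel NaBH4 in EtOH reduces 6 to (2E,4E,6E,8E,10E,12E)-2,7,11-trimethyl-13-[(1R)-2,6,6-trimethylcyclohex-2-en-1-yl]trideca-2,4,6,8,10,12-hexaen-1-ol F4, and PPh3·HBr in MeOH converts this into [(2E,4E,6E,8E,10E,12E)-2,7,11-trimethyl-13-[(1R)-2,6,6-trimethylcyclohex-2-en-1-yl]trideca-2,4,6,8,10,12-hexaen-1-yl]triphenylphosphonium bromide F5. Wittig reaction of F3 with F5 (NaOMe, CH2Cl2/MeOH) forms C11=C12 and gives 14.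

Step 5. The one-flask oxidation and ylide trapping may stall at the hindered, fully substituted epoxy aldehyde. The fallback is a C5 homologation that bypasses 11 and 12; it sets out from 8 and comes back at 13. Alcohol 8 is oxidised with SO3·pyridine, DMSO and Et3N, and aldehyde 10 is isolated. Horner–Wadsworth–Emmons reaction with the more nucleophilic anion of ethyl (2E)-4-(diethoxyphosphoryl)-3-methylbut-2-enoate (NaH, THF) gives ethyl (2E,4E)-3-methyl-5-[(1S,6R)-2,2,6-trimethyl-7-oxabicyclo[4.1.0]heptan-1-yl]penta-2,4-dienoate F6. i-Bu2AlH at −78 °C gives (2E,4E)-3-methyl-5-[(1S,6R)-2,2,6-trimethyl-7-oxabicyclo[4.1.0]heptan-1-yl]penta-2,4-dien-1-ol F7. CBr4 and PPh3 in CH2Cl2 at 0 °C give, without isolation, (1S,6R)-1-[(1E,3E)-5-bromo-3-methylpenta-1,3-dien-1-yl]-2,2,6-trimethyl-7-oxabicyclo[4.1.0]heptane F8, which further PPh3 quaternises under neutral conditions to 13.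

Further compounds
F1 | step 9 | (5R,8S,6'R)-5,8-epoxy-5,8-dihydro-β,ε-carotene | CC1=CCCC(C)(C)[C@H]1/C=C/C(C)=C/C=C/C(C)=C/C=C/C=C(C)/C=C/C=C(\C)[C@@H]1C=C2C(C)(C)CCC[C@@]2(C)O1
F2 | step 7 | (2E,4E)-3-methyl-5-[(1S,6R)-2,2,6-trimethyl-7-oxabicyclo[4.1.0]heptan-1-yl]penta-2,4-dienenitrile | C[C@@]12CCCC(C)(C)[C@]1(/C=C/C(C)=C/C#N)O2
F3 | step 7 | (2E,4E)-3-methyl-5-[(1S,6R)-2,2,6-trimethyl-7-oxabicyclo[4.1.0]heptan-1-yl]penta-2,4-dienal | C[C@@]12CCCC(C)(C)[C@]1(/C=C/C(C)=C/C=O)O2
F4 | step 7 | (2E,4E,6E,8E,10E,12E)-2,7,11-trimethyl-13-[(1R)-2,6,6-trimethylcyclohex-2-en-1-yl]trideca-2,4,6,8,10,12-hexaen-1-ol | CC1=CCCC(C)(C)[C@H]1/C=C/C(C)=C/C=C/C(C)=C/C=C/C=C(C)/CO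
F5 | step 7 | [(2E,4E,6E,8E,10E,12E)-2,7,11-trimethyl-13-[(1R)-2,6,6-trimethylcyclohex-2-en-1-yl]trideca-2,4,6,8,10,12-hexaen-1-yl]triphenylphosphonium bromide | CC1=CCCC(C)(C)[C@H]1/C=C/C(C)=C/C=C/C(C)=C/C=C/C=C(C)/C[P+](c1ccccc1)(c1ccccc1)c1ccccc1.[Br-]
F6 | step 5 | ethyl (2E,4E)-3-methyl-5-[(1S,6R)-2,2,6-trimethyl-7-oxabicyclo[4.1.0]heptan-1-yl]penta-2,4-dienoate | C[C@@]12CCCC(C)(C)[C@]1(/C=C/C(C)=C/C(=O)OCC)O2
F7 | step 5 | (2E,4E)-3-methyl-5-[(1S,6R)-2,2,6-trimethyl-7-oxabicyclo[4.1.0]heptan-1-yl]penta-2,4-dien-1-ol | C[C@@]12CCCC(C)(C)[C@]1(/C=C/C(C)=C/CO)O2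
F8 | step 5 | (1S,6R)-1-[(1E,3E)-5-bromo-3-methylpenta-1,3-dien-1-yl]-2,2,6-trimethyl-7-oxabicyclo[4.1.0]heptane | C[C@@]12CCCC(C)(C)[C@]1(/C=C/C(C)=C/CBr)O2
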